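The benzene ring is built last, by cutting C4–C5 and C6–C7 of the dihydrobenzofuran. The arene carries the acetyl group on C5 para to the ring oxygen O1 (on C7a) and the hydroxyl on C6, the pattern expected when a 2-alkoxydiene meets a β-alkoxy ynone. In one operation, [4+2] cycloaddition and dehydrogenation in the same flask close the carbocycle and place both substituents. The diene is an enantiopure 2,3-dimethylideneoxolane that already holds the cis C2 isopropenyl and C3 silyloxy groups (set by alkoxyallylboration, carried through a lactone); the dienophile is a silylethoxy ynone. Desilylation and one esterification finish the synthesis.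

Key step: step 12

Remark: the target is read as the 2,3-cis (2S,3S) dihydrobenzofuran whose ester is the (2Z) acid (carboxyl cis to the C3 methyl, angelate type); allyl methoxymethyl ether is made in step 1 because its commercial supply is not assumed.

Step 1
Reactants: 1 prop-2-en-1-ol (allyl alcohol)
Product: 2 3-(methoxymethoxy)prop-1-ene
Conditions: MOMCl, i-Pr2NEt, CH2Cl2, 0 °C to rt
Reagents that add atoms: chloromethyl methyl ether, COCCl
Why: Williamson-type O-alkylation with the α-chloro ether gives the MOM acetal, whose oxygen atoms later chelate lithium and fix the Z geometry of the allyl anion.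

Step 2
Reactants: 2 3-(methoxymethoxy)prop-1-ene, 3 methacrolein (2-methylprop-2-enal)
Product: 5 (3S,4S)-4-(methoxymethoxy)-2-methylhexa-1,5-dien-3-ol, via Z-alkoxyallylborane 4 (not isolated)
Conditions: s-BuLi, THF, −78 °C; (+)-Ipc2BOMe; BF3·OEt2; then 3, −78 °C; NaOH, H2O2, 0 °C to rt
Reagents that add atoms: none
Why: Brown alkoxyallylboration: the chelated Z-alkoxyallyllithium is transferred to boron and borane 4 adds through a closed chair (Zimmerman–Traxler) transition state, so the Z geometry gives the syn C3/C4 relationship while the isopinocampheyl groups (from (−)-α-pinene) direct attack to the Re face of the aldehyde, setting C3 as S and with it C4 as S.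

Step 3
Reactants: 5 (3S,4S)-4-(methoxymethoxy)-2-methylhexa-1,5-dien-3-ol
Product: 7 (3S,4S)-3-(methoxymethoxy)-5-methylhex-5-ene-1,4-diol, via bis(disiamylboryl) adduct 6 (not isolated)
Conditions: Sia2BH (2.2 equiv, from BH3·THF and 2-methylbut-2-ene), THF, 0 °C; then NaOH, H2O2
Reagents that add atoms: hydrogen peroxide, OO
Why: Hydroboration–oxidation: the hindered dialkylborane first caps the hydroxyl as a borinate and then adds anti-Markovnikov to the monosubstituted vinyl group much faster than to the 1,1-disubstituted isopropenyl group, and oxidation replaces boron by hydroxyl without touching either stereocentre.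

Step 4
Reactants: 7 (3S,4S)-3-(methoxymethoxy)-5-methylhex-5-ene-1,4-diol
Product: 9 (4S,5S)-4-(methoxymethoxy)-5-(prop-1-en-2-yl)oxolan-2-one, via lactol 8 (not isolated)
Conditions: TEMPO (cat.), PhI(OAc)2, CH2Cl2, rt
Reagents that add atoms: none
Why: Oxoammonium (TEMPO) oxidation is selective for the primary alcohol, the hydroxy aldehyde closes to the five-membered lactol 8 and this is oxidised on to the γ-lactone, which locks the syn diol as the cis-4,5-disubstituted ring.

Step 5
Reactants: 9 (4S,5S)-4-(methoxymethoxy)-5-(prop-1-en-2-yl)oxolan-2-one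
Product: 10 (4S,5S)-4-hydroxy-5-(prop-1-en-2-yl)oxolan-2-one
Conditions: ZnBr2, n-PrSH, CH2Cl2, 0 °C to rt
Reagents that add atoms: none
Why: Lewis acid-assisted acetal cleavage: ZnBr2 activates the MOM oxygen and the thiol captures the methoxymethyl group, freeing the hydroxyl under conditions that should leave the lactone and the isopropenyl group alone.

Step 6
Reactants: 10 (4S,5S)-4-hydroxy-5-(prop-1-en-2-yl)oxolan-2-one
Product: 11 (3S,4S,5S)-3-[(dimethylamino)methyl]-4-hydroxy-5-(prop-1-en-2-yl)oxolan-2-one
Conditions: LDA (2.3 equiv), THF, −78 to −40 °C; Me2N=CH2+ I−, −78 to 0 °C; H2O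
Reagents that add atoms: N,N-dimethylmethylideneammonium iodide (Eschenmoser's salt), C=[N+](C)C.[I-]
Why: Mannich reaction of the alkoxide–enolate dianion (Fráter–Seebach type): because the β-oxygen is an alkoxide it cannot be expelled, and the iminium ion enters anti to it to give the 3,4-trans product, a C3 centre that is erased in step 7.

Step 7
Reactants: 11 (3S,4S,5S)-3-[(dimethylamino)methyl]-4-hydroxy-5-(prop-1-en-2-yl)oxolan-2-one
Product: 13 (4S,5S)-4-hydroxy-3-methylidene-5-(prop-1-en-2-yl)oxolan-2-one, via trimethylammonium iodide 12 (not isolated)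
Conditions: MeI, MeOH, rt; evaporate; NaHCO3, CH2Cl2/H2O, rt
Reagents that add atoms: none
Why: Exhaustive N-methylation turns the amine into a leaving group and mild base then removes the acidic C3 proton (E1cB, Hofmann-type elimination), giving the exocyclic methylene without disturbing C4 or C5.

Step 8
Reactants: 13 (4S,5S)-4-hydroxy-3-methylidene-5-(prop-1-en-2-yl)oxolan-2-one
Product: 14 (4S,5S)-4-{[tert-butyl(dimethyl)silyl]oxy}-3-methylidene-5-(prop-1-en-2-yl)oxolan-2-one
Conditions: TBSOTf, 2,6-lutidine, CH2Cl2, −78 to 0 °C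
Reagents that add atoms: tert-butyldimethylsilyl trifluoromethanesulfonate, CC(C)(C)[Si](C)(C)OS(=O)(=O)C(F)(F)F
Why: Silylation of the secondary alcohol with a silyl triflate and a hindered, non-nucleophilic base avoids conjugate addition to the α-methylene lactone and installs a group that survives the titanium and quinone reagents and leaves with fluoride.

Step 9
Reactants: 14 (4S,5S)-4-{[tert-butyl(dimethyl)silyl]oxy}-3-methylidene-5-(prop-1-en-2-yl)oxolan-2-one
Product: 15 tert-butyl(dimethyl){[(2S,3S)-4,5-dimethylidene-2-(prop-1-en-2-yl)oxolan-3-yl]oxy}silane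
Conditions: Cp2TiMe2 (2.5 equiv), PhMe, 65 °C, dark; filtration through basic alumina
Reagents that add atoms: dimethyltitanocene, [CH3-].[CH3-].[Ti+4].c1cc[cH-]c1.c1cc[cH-]c1
Why: Petasis methylenation: Cp2Ti=CH2, released thermally from Cp2TiMe2, adds [2+2] to the lactone carbonyl and cycloreverts to the enol ether under neutral conditions that conjugated esters and lactones tolerate, so the acid-sensitive 2-alkoxydiene should form without migration of either double bond.

Step 10
Reactants: 16 2-(trimethylsilyl)ethanol, 17 trichloroethylene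
Product: 18 {2-[(E)-1,2-dichloroethenyl]oxyethyl}(trimethyl)silane
Conditions: KH, THF, 0 °C; then 17, −50 °C to rt
Reagents that add atoms: none
Why: Addition–elimination via dichloroacetylene: the potassium alkoxide dehydrochlorinates trichloroethylene and adds anti to the resulting dichloroalkyne, giving the (E)-1,2-dichlorovinyl ether.

Step 11
Reactants: 18 {2-[(E)-1,2-dichloroethenyl]oxyethyl}(trimethyl)silane
Product: 20 4-[2-(trimethylsilyl)ethoxy]but-3-yn-2-one, via lithium alkoxyacetylide 19 (not isolated)
Conditions: n-BuLi (2.2 equiv), THF, −78 to −40 °C; MeC(O)N(OMe)Me, −78 to 0 °C; pH 7 buffer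
Reagents that add atoms: N-methoxy-N-methylacetamide, CON(C)C(C)=O
Why: n-BuLi effects β-elimination of LiCl and then chlorine–lithium exchange to give acetylide 19, which is acylated only once by the Weinreb amide because the chelated tetrahedral adduct survives until work-up.

Step 12
Reactants: 15 tert-butyl(dimethyl){[(2S,3S)-4,5-dimethylidene-2-(prop-1-en-2-yl)oxolan-3-yl]oxy}silane, 20 4-[2-(trimethylsilyl)ethoxy]but-3-yn-2-one
Product: 22 1-[(2S,3S)-3-{[tert-butyl(dimethyl)silyl]oxy}-2-(prop-1-en-2-yl)-6-[2-(trimethylsilyl)ethoxy]-2,3-dihydro-1-benzofuran-5-yl]ethan-1-one, via 1,4-cyclohexadiene adduct 21 (not isolated)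
Conditions: 20 (1.5 equiv), PhMe (1 M), 2,6-di-tert-butylpyridine (0.1 equiv), BHT (cat.), 60 °C; then DDQ (1.1 equiv), NaHCO3 (s), 0 °C
Reagents that add atoms: none
Why: Proposed new method: the s-cis-locked exocyclic diene 15 is a 2-alkoxydiene whose enol-ether terminus C7 carries the largest HOMO coefficient, so in an asynchronous concerted [4+2] (a stepwise Michael addition–ring closure would give the same connectivity) it bonds to the alkoxy-bearing β-carbon of ynone 20, the site of the largest LUMO coefficient, while C4 bonds to the acyl-bearing carbon, forming C6–C7 and C4–C5 and giving 1,4-cyclohexadiene 21; DDQ then abstracts hydride from the doubly allylic C4/C7 positions and proton loss gives the benzene ring. The closest known reaction type is the Diels–Alder addition of exocyclic 2-alkoxy-1,3-dienes to acetylenic ketones followed by quinone dehydrogenation, which has not been shown for a 2,3-dimethylideneoxolane with a donor-substituted ynone. The six-membered carbocycle is closed by intermolecular cycloaddition, both new bonds forming across the diene termini in one step. No stereocentre is created, and C2 and C3 (set in step 2) are spectators that meet no benzylic cation because the arene does not yet exist. The step needs regioselectivity, secured by the matched polarisation of the partners (O1 on C7a sends the acetyl group para, to C5, and the ynone oxygen to C6), and it needs the allylic C3 silyloxy group to survive, secured by hindered-base buffering, a moderate temperature that also spares the ynol ether, and immediate oxidation of 21.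

Step 13
Reactants: 22 1-[(2S,3S)-3-{[tert-butyl(dimethyl)silyl]oxy}-2-(prop-1-en-2-yl)-6-[2-(trimethylsilyl)ethoxy]-2,3-dihydro-1-benzofuran-5-yl]ethan-1-one
Product: 23 1-[(2S,3S)-3,6-dihydroxy-2-(prop-1-en-2-yl)-2,3-dihydro-1-benzofuran-5-yl]ethan-1-one
Conditions: TBAF (3.5 equiv), THF, 0 °C to rt; AcOH quench
Reagents that add atoms: none
Why: Fluoride-induced desilylation: the silyl ether gives the C3 alkoxide and the silylethyl ether fragments (β-elimination with loss of ethene) to the C6 phenoxide, a good leaving group because it is ortho to the acetyl group, while neither stereocentre is touched and the weak-acid quench avoids ionisation at benzylic C3.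

Step 14
Reactants: 24 (E)-but-2-enal (crotonaldehyde)
Product: 25 (2Z)-2-iodobut-2-enal
Conditions: I2, K2CO3, DMAP (cat.), THF/H2O (1:1), rt
Reagents that add atoms: iodine, II
Why: α-Iodination of the enal by conjugate addition of DMAP, iodination of the enolate and elimination of DMAP (Morita–Baylis–Hillman-type pathway) should give the thermodynamically preferred Z isomer with iodine cis to methyl.

Step 15
Reactants: 25 (2Z)-2-iodobut-2-enal
Product: 26 (2Z)-2-iodobut-2-en-1-ol
Conditions: NaBH4, CeCl3·7H2O, MeOH, 0 °C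
Reagents that add atoms: none
Why: Luche reduction delivers hydride to the carbonyl only (1,2-reduction), leaving the vinyl iodide and its geometry intact.

Step 16
Reactants: 26 (2Z)-2-iodobut-2-en-1-ol
Product: 28 (2Z)-2-(hydroxymethyl)but-2-enoic acid, via dilithio species 27 (not isolated)
Conditions: n-BuLi (1.0 equiv) then t-BuLi (2.1 equiv), Et2O, −78 °C; CO2 (g), −78 to 0 °C; 1 M HCl
Reagents that add atoms: carbon dioxide, O=C=O
Why: Deprotonation of the hydroxyl followed by iodine–lithium exchange gives the configurationally stable alkenyllithium 27, and carboxylation with retention places the carboxyl group cis to methyl, which is the Z geometry of the side chain.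

Step 17
Reactants: 28 (2Z)-2-(hydroxymethyl)but-2-enoic acid
Product: 29 (2Z)-2-[(acetyloxy)methyl]but-2-enoic acid
Conditions: Ac2O, pyridine, CH2Cl2, 0 °C to rt; H2O
Reagents that add atoms: acetic anhydride, CC(=O)OC(C)=O
Why: Acylation of the primary allylic alcohol with acetic anhydride and pyridine, without a strongly nucleophilic amine that could trigger SN2' scrambling of the alkene, should give the acetoxy acid after aqueous work-up.

Step 18
Reactants: 23 1-[(2S,3S)-3,6-dihydroxy-2-(prop-1-en-2-yl)-2,3-dihydro-1-benzofuran-5-yl]ethan-1-one, 29 (2Z)-2-[(acetyloxy)methyl]but-2-enoic acid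
Product: 31 (2S,3S)-5-acetyl-6-hydroxy-2-(prop-1-en-2-yl)-2,3-dihydro-1-benzofuran-3-yl (2Z)-2-[(acetyloxy)methyl]but-2-enoate, via acid chloride 30 (not isolated)
Conditions: 29 (1.3 equiv), 1-chloro-N,N,2-trimethylprop-1-en-1-amine (1.25 equiv), CH2Cl2, 0 °C; then 23, pyridine, CH2Cl2, 0 °C to rt
Reagents that add atoms: none
Why: Acylation of the secondary alcohol by acid chloride 30, made under neutral conditions (Ghosez reagent) so that neither HCl nor a nucleophilic catalyst isomerises the Z alkene or displaces the allylic acetate; the C6 phenol is hydrogen-bonded to the C5 acetyl group and far less nucleophilic than the C3 hydroxyl, and the C3–O bond is not broken, so the 2,3-cis configuration is retained.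

Compound list
1 | prop-2-en-1-ol (allyl alcohol) | C=CCO | starting material
2 | 3-(methoxymethoxy)prop-1-ene | C=CCOCOC | intermediate
3 | methacrolein (2-methylprop-2-enal) | C=C(C)C=O | starting material
4 | [(2Z)-3-(methoxymethoxy)prop-2-en-1-yl]bis(isopinocampheyl)borane (Ipc groups of the (−)-α-pinene series; not isolated) | COCO/C=C\CB([C@H]1C[C@H]2C[C@@H]([C@@H]1C)C2(C)C)[C@H]1C[C@H]2C[C@@H]([C@@H]1C)C2(C)C | intermediate
5 | (3S,4S)-4-(methoxymethoxy)-2-methylhexa-1,5-dien-3-ol | C=C(C)[C@H](O)[C@@H](OCOC)C=C | intermediate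
6 | O,C-bis(disiamylboryl) hydroboration adduct of 5 (not isolated) | C=C(C)[C@H](OB(C(C)C(C)C)C(C)C(C)C)[C@@H](OCOC)CCB(C(C)C(C)C)C(C)C(C)C | intermediate
7 | (3S,4S)-3-(methoxymethoxy)-5-methylhex-5-ene-1,4-diol | C=C(C)[C@H](O)[C@@H](OCOC)CCO | intermediate
8 | (4S,5S)-4-(methoxymethoxy)-5-(prop-1-en-2-yl)oxolan-2-ol (lactol; not isolated) | C=C(C)[C@@H]1OC(O)C[C@@H]1OCOC | intermediate
9 | (4S,5S)-4-(methoxymethoxy)-5-(prop-1-en-2-yl)oxolan-2-one | C=C(C)[C@@H]1OC(=O)C[C@@H]1OCOC | intermediate
10 | (4S,5S)-4-hydroxy-5-(prop-1-en-2-yl)oxolan-2-one | C=C(C)[C@@H]1OC(=O)C[C@@H]1O | intermediate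
11 | (3S,4S,5S)-3-[(dimethylamino)methyl]-4-hydroxy-5-(prop-1-en-2-yl)oxolan-2-one | C=C(C)[C@@H]1OC(=O)[C@@H](CN(C)C)[C@@H]1O | intermediate
12 | {[(3S,4S,5S)-4-hydroxy-2-oxo-5-(prop-1-en-2-yl)oxolan-3-yl]methyl}(trimethyl)azanium iodide (not isolated) | C=C(C)[C@@H]1OC(=O)[C@@H](C[N+](C)(C)C)[C@@H]1O.[I-] | intermediate
13 | (4S,5S)-4-hydroxy-3-methylidene-5-(prop-1-en-2-yl)oxolan-2-one | C=C(C)[C@@H]1OC(=O)C(=C)[C@@H]1O | intermediate
14 | (4S,5S)-4-{[tert-butyl(dimethyl)silyl]oxy}-3-methylidene-5-(prop-1-en-2-yl)oxolan-2-one | C=C(C)[C@@H]1OC(=O)C(=C)[C@@H]1O[Si](C)(C)C(C)(C)C | intermediate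
15 | tert-butyl(dimethyl){[(2S,3S)-4,5-dimethylidene-2-(prop-1-en-2-yl)oxolan-3-yl]oxy}silane | C=C(C)[C@@H]1OC(=C)C(=C)[C@@H]1O[Si](C)(C)C(C)(C)C | intermediate
16 | 2-(trimethylsilyl)ethanol | C[Si](C)(C)CCO | starting material
17 | trichloroethylene | ClC=C(Cl)Cl | starting material
18 | {2-[(E)-1,2-dichloroethenyl]oxyethyl}(trimethyl)silane | C[Si](C)(C)CCO/C(Cl)=C\Cl | intermediate
19 | lithium [2-(trimethylsilyl)ethoxy]acetylide (not isolated) | C[Si](C)(C)CCOC#C[Li] | intermediate
20 | 4-[2-(trimethylsilyl)ethoxy]but-3-yn-2-one | C[Si](C)(C)CCOC#CC(C)=O | intermediate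
21 | 1-[(2S,3S)-3-{[tert-butyl(dimethyl)silyl]oxy}-2-(prop-1-en-2-yl)-6-[2-(trimethylsilyl)ethoxy]-2,3,4,7-tetrahydro-1-benzofuran-5-yl]ethan-1-one (not isolated) | C=C(C)[C@@H]1OC2=C(CC(C(C)=O)=C(OCC[Si](C)(C)C)C2)[C@@H]1O[Si](C)(C)C(C)(C)C | intermediate
22 | 1-[(2S,3S)-3-{[tert-butyl(dimethyl)silyl]oxy}-2-(prop-1-en-2-yl)-6-[2-(trimethylsilyl)ethoxy]-2,3-dihydro-1-benzofuran-5-yl]ethan-1-one | C=C(C)[C@@H]1Oc2cc(OCC[Si](C)(C)C)c(C(C)=O)cc2[C@@H]1O[Si](C)(C)C(C)(C)C | intermediate
23 | 1-[(2S,3S)-3,6-dihydroxy-2-(prop-1-en-2-yl)-2,3-dihydro-1-benzofuran-5-yl]ethan-1-one | C=C(C)[C@@H]1Oc2cc(O)c(C(C)=O)cc2[C@@H]1O | intermediate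
24 | (E)-but-2-enal (crotonaldehyde) | C/C=C/C=O | starting material
25 | (2Z)-2-iodobut-2-enal | C/C=C(\I)C=O | intermediate
26 | (2Z)-2-iodobut-2-en-1-ol | C/C=C(\I)CO | intermediate
27 | lithium (2E)-2-lithiobut-2-en-1-olate (lithium cis to methyl; not isolated) | C/C=C(\[Li])CO[Li] | intermediate
28 | (2Z)-2-(hydroxymethyl)but-2-enoic acid | C/C=C(\C(=O)O)CO | intermediate
29 | (2Z)-2-[(acetyloxy)methyl]but-2-enoic acid | C/C=C(\C(=O)O)COC(C)=O | intermediate
30 | (2Z)-2-[(acetyloxy)methyl]but-2-enoyl chloride (not isolated) | C/C=C(\C(Cl)=O)COC(C)=O | intermediate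
31 | (2S,3S)-5-acetyl-6-hydroxy-2-(prop-1-en-2-yl)-2,3-dihydro-1-benzofuran-3-yl (2Z)-2-[(acetyloxy)methyl]but-2-enoate (CNP0193314.1) | C=C(C)[C@@H]1Oc2cc(O)c(C(C)=O)cc2[C@@H]1OC(=O)/C(=C\C)COC(C)=O | target

Total step count: 18.
Longest linear sequence: 12 steps (steps 1–9, 12, 13 and 18). The ynone (steps 10–11) and the side-chain acid (steps 14–17) are made separately.

Steps most likely to fail

Step 12 (Proposed new method). The donor-substituted ynone may add too slowly, so that the ynol ether fragments thermally or the diene dimerises first. The regiochemistry may also erode, or trace acid may expel silanol from the diene or from adduct 21 and lead to a furan or benzofuran. The fallback uses known chemistry and sets out from diene 15. Cycloaddition with commercial but-3-yn-2-one, the established type of partner for 2-alkoxydienes, should give the para adduct, 1-[(2S,3S)-3-silyloxy-2-isopropenyl-2,3,4,7-tetrahydro-1-benzofuran-5-yl]ethanone F1. DDQ would convert it into the aryl ketone F2. Ketone-directed ortho C–H borylation (B2pin2, [Ir(OMe)(cod)]2, AsPh3) should then functionalise the less hindered ortho position C6 to give the aryl boronate F3. Oxidation with NaBO3 would give the C6 phenol F4, and TBAF would remove the silyl ether, so the fallback rejoins the route at diol 23.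

Step 9. The titanium methylidene may react with the conjugated exocyclic alkene instead of the carbonyl, conversion may stall, or the dienyl ether may decompose through acid-induced ionisation during isolation. The fallback sets out from lactone 14 and uses a modified Julia olefination. Lithiated 2-(methylsulfonyl)-1,3-benzothiazole (LiHMDS, THF, −78 °C) would add to the lactone carbonyl to give the hemiketal sulfone F5. DBU would then induce Smiles rearrangement and loss of sulfur dioxide and benzothiazolol, delivering the exocyclic enol ether and rejoining the route at diene 15.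

Step 18. The phenol may be acylated in competition with the alcohol, the activated acid may isomerise from Z to E, or ionisation at benzylic C3 may lead to elimination towards the benzofuran. The fallback sets out from 22 and keeps the phenol masked during acylation. HF·pyridine (THF/pyridine, 0 °C) would cleave only the silyl ether and give the alcohol F6, which still carries the silylethyl aryl ether. Acylation with acid chloride 30 and pyridine would give the protected ester F7. TBAF buffered with AcOH would finally cleave the silylethyl ether while keeping the phenol protonated, rejoining the route at target 31.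

Further compounds
F1 | step 12 | 1-[(2S,3S)-3-{[tert-butyl(dimethyl)silyl]oxy}-2-(prop-1-en-2-yl)-2,3,4,7-tetrahydro-1-benzofuran-5-yl]ethan-1-one | C=C(C)[C@@H]1OC2=C(CC(C(C)=O)=CC2)[C@@H]1O[Si](C)(C)C(C)(C)C
F2 | step 12 | 1-[(2S,3S)-3-{[tert-butyl(dimethyl)silyl]oxy}-2-(prop-1-en-2-yl)-2,3-dihydro-1-benzofuran-5-yl]ethan-1-one | C=C(C)[C@@H]1Oc2ccc(C(C)=O)cc2[C@@H]1O[Si](C)(C)C(C)(C)C
F3 | step 12 | 1-[(2S,3S)-3-{[tert-butyl(dimethyl)silyl]oxy}-2-(prop-1-en-2-yl)-6-(4,4,5,5-tetramethyl-1,3,2-dioxaborolan-2-yl)-2,3-dihydro-1-benzofuran-5-yl]ethan-1-one | C=C(C)[C@@H]1Oc2cc(B3OC(C)(C)C(C)(C)O3)c(C(C)=O)cc2[C@@H]1O[Si](C)(C)C(C)(C)C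
F4 | step 12 | 1-[(2S,3S)-3-{[tert-butyl(dimethyl)silyl]oxy}-6-hydroxy-2-(prop-1-en-2-yl)-2,3-dihydro-1-benzofuran-5-yl]ethan-1-one | C=C(C)[C@@H]1Oc2cc(O)c(C(C)=O)cc2[C@@H]1O[Si](C)(C)C(C)(C)C
F5 | step 9 | (4S,5S)-2-[(1,3-benzothiazol-2-ylsulfonyl)methyl]-4-{[tert-butyl(dimethyl)silyl]oxy}-3-methylidene-5-(prop-1-en-2-yl)oxolan-2-ol | C=C(C)[C@@H]1OC(O)(CS(=O)(=O)c2nc3ccccc3s2)C(=C)[C@@H]1O[Si](C)(C)C(C)(C)C
F6 | step 18 | 1-[(2S,3S)-3-hydroxy-2-(prop-1-en-2-yl)-6-[2-(trimethylsilyl)ethoxy]-2,3-dihydro-1-benzofuran-5-yl]ethan-1-one | C=C(C)[C@@H]1Oc2cc(OCC[Si](C)(C)C)c(C(C)=O)cc2[C@@H]1O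
F7 | step 18 | (2S,3S)-5-acetyl-2-(prop-1-en-2-yl)-6-[2-(trimethylsilyl)ethoxy]-2,3-dihydro-1-benzofuran-3-yl (2Z)-2-[(acetyloxy)methyl]but-2-enoate | C=C(C)[C@@H]1Oc2cc(OCC[Si](C)(C)C)c(C(C)=O)cc2[C@@H]1OC(=O)/C(=C\C)COC(C)=O
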